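**Strategy.** The 2,2-dimethyl-2H-pyran (O2', CMe2, CH=CH, C3', C2' of ring B) is disconnected last, to a (3R)-2'-hydroxyisoflavan and prenal. In the key step a phenylboronic acid template ties prenal to O2' and delivers it to C3', the only free ortho carbon of that phenol because C1' carries the chroman C3. The benzodioxaborin then collapses to an ortho-quinone methide whose oxa-6π electrocyclization closes the pyran, so the C–C and C–O bonds form in one operation. The precursor is the 7,4'-bis-silylated 2'-phenol, obtained from a Suzuki-derived isoflavone by asymmetric transfer hydrogenation with dynamic kinetic resolution, hydrogenolysis and selective silylation.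

Key step: step 7

Remark: isoflavan numbering is used (chroman O1, C2, C3, C4, C4a to C8a; ring B primed, C1' on C3); 1 and 5 are taken as purchasable, 5 being otherwise one lithiation–borylation step from 1-bromo-2,4-bis(benzyloxy)benzene.

**Step 1**
Reactants: 1 1-(2,4-dihydroxy-6-methoxyphenyl)ethan-1-one
Product: 2 1-[4-(benzyloxy)-2-hydroxy-6-methoxyphenyl]ethan-1-one
Conditions: BnBr (1.05 equiv), K2CO3, acetone, reflux
Reagents that add atoms: benzyl bromide, BrCc1ccccc1
Why: Williamson ether synthesis should be selective for the 4-OH because the 2-OH is locked in a hydrogen bond to the acetyl carbonyl and is the weaker nucleophile.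

**Step 2**
Reactants: 2 1-[4-(benzyloxy)-2-hydroxy-6-methoxyphenyl]ethan-1-one
Product: 4 7-(benzyloxy)-3-iodo-5-methoxy-4H-chromen-4-one, via enaminone 3 (not isolated)
Conditions: Me2NCH(OMe)2, toluene, 95 °C; evaporate; then I2, CHCl3, rt
Reagents that add atoms: N,N-dimethylformamide dimethyl acetal, COC(OC)N(C)C; iodine, II
Why: Condensation of the methyl ketone with the formamide acetal should give enaminone 3, and iodine should then iodinate its α-carbon and induce attack of the phenol oxygen on the iminium carbon with loss of dimethylamine (iodine-mediated enaminone cyclization to a 3-iodochromone), which closes ring C.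

**Step 3**
Reactants: 4 7-(benzyloxy)-3-iodo-5-methoxy-4H-chromen-4-one; 5 [2,4-bis(benzyloxy)phenyl]boronic acid
Product: 6 7-(benzyloxy)-3-[2,4-bis(benzyloxy)phenyl]-5-methoxy-4H-chromen-4-one
Conditions: PdCl2(dppf) (5 mol %), K2CO3, 1,4-dioxane/H2O, 80 °C
Reagents that add atoms: none
Why: Suzuki–Miyaura cross-coupling of the C3 iodide with the electron-rich arylboronic acid should form the C3–C1' bond under mild carbonate conditions that leave the chromone ring intact.

**Step 4**
Reactants: 6 7-(benzyloxy)-3-[2,4-bis(benzyloxy)phenyl]-5-methoxy-4H-chromen-4-one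
Product: 8 (3R,4R)-7-(benzyloxy)-3-[2,4-bis(benzyloxy)phenyl]-5-methoxychroman-4-ol, via racemic isoflavanone 7 (not isolated)
Conditions: RuCl[(R,R)-TsDPEN](p-cymene) (5 mol %), HCO2H/Et3N, EtOAc, 40 °C
Reagents that add atoms: none
Why: Noyori-type asymmetric transfer hydrogenation should first reduce the C2=C3 bond to the racemic isoflavanone 7, whose acidic C3–H epimerizes in the amine medium, and the (R,R) catalyst should then reduce the carbonyl of the matched enantiomer from the face anti to the 3-aryl group (dynamic kinetic resolution), so that C4 is set R by the catalyst and C3 is set R by the cis relationship.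

**Step 5**
Reactants: 8 (3R,4R)-7-(benzyloxy)-3-[2,4-bis(benzyloxy)phenyl]-5-methoxychroman-4-ol
Product: 9 4-[(3R)-7-hydroxy-5-methoxychroman-3-yl]benzene-1,3-diol
Conditions: H2 (4 bar), 10% Pd/C, EtOH/AcOH, rt
Reagents that add atoms: none
Why: Catalytic hydrogenolysis should cleave the three benzyl ethers and the C4–O bond, which is benzylic to a ring carrying ortho and para oxygen donors, while C3 keeps its R configuration because it is no longer next to a carbonyl and is not touched.

**Step 6**
Reactants: 9 4-[(3R)-7-hydroxy-5-methoxychroman-3-yl]benzene-1,3-diol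
Product: 10 5-[(tert-butyldimethylsilyl)oxy]-2-[(3R)-7-[(tert-butyldimethylsilyl)oxy]-5-methoxychroman-3-yl]phenol
Conditions: TBSCl (2.05 equiv), imidazole, DMF, −20 to 0 °C
Reagents that add atoms: tert-butyldimethylsilyl chloride, CC(C)(C)[Si](C)(C)Cl
Why: Silylation with a bulky chlorosilane should take the two unhindered phenols (7-OH and 4'-OH) and leave the 2'-OH free, because that hydroxyl is flanked by the secondary chroman C3 (sterically controlled site-selective protection).

**Step 7**
Reactants: 10 5-[(tert-butyldimethylsilyl)oxy]-2-[(3R)-7-[(tert-butyldimethylsilyl)oxy]-5-methoxychroman-3-yl]phenol; 11 3-methylbut-2-enal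
Product: 14 (3R)-7-[(tert-butyldimethylsilyl)oxy]-3-{5-[(tert-butyldimethylsilyl)oxy]-2,2-dimethyl-2H-chromen-8-yl}-5-methoxychroman, via benzodioxaborin 12 (not isolated), via ortho-quinone methide 13 (not isolated)
Conditions: PhB(OH)2 (1.2 equiv), EtCO2H (cat.), toluene, reflux, azeotropic removal of water
Reagents that add atoms: none
Why: Phenol 10 and PhB(OH)2 should form an aryl phenylboronate that binds prenal at boron and delivers its carbonyl carbon intramolecularly to the ortho carbon, giving benzodioxaborin 12, which in hot toluene with propionic acid should lose PhB(OH)2 to give the ortho-quinone methide 13. The closest known reaction type is the phenylboronic acid-mediated ortho-specific condensation of phenols with enals to 2H-chromenes, a formal [3+3] annulation. The pyran ring closes by thermal oxa-6π electrocyclization of 13, which forms the O–CMe2 bond after the C3'–CH bond has been made by the boron-tethered ortho-hydroxyalkylation. No stereocentre is created, since the carbinol carbon of 12 becomes sp2, and C3 of the chroman is remote and not epimerizable under weak acid. The step needs ortho- and site-selectivity: the boron tether enforces ortho attack, C1' is blocked by the chroman so only C3' (activated by O2' and O4') can react, the silylated O4' cannot take part in the electrocyclization, and ring A has no free phenol to engage boron.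

**Step 8**
Reactants: 14 (3R)-7-[(tert-butyldimethylsilyl)oxy]-3-{5-[(tert-butyldimethylsilyl)oxy]-2,2-dimethyl-2H-chromen-8-yl}-5-methoxychroman
Product: 15 (3R)-3-(5-hydroxy-2,2-dimethyl-2H-chromen-8-yl)-5-methoxychroman-7-ol
Conditions: Bu4NF (2.2 equiv), AcOH (2.2 equiv), THF, 0 °C
Reagents that add atoms: none
Why: Fluoride-mediated cleavage of the two aryl silyl ethers, buffered with acetic acid, should release both phenols without affecting the chromene double bond, the methyl ether or the stereocentre.

**Compound list**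

1 | 1-(2,4-dihydroxy-6-methoxyphenyl)ethan-1-one | CC(=O)c1c(O)cc(O)cc1OC | starting material
2 | 1-[4-(benzyloxy)-2-hydroxy-6-methoxyphenyl]ethan-1-one | CC(=O)c1c(O)cc(OCc2ccccc2)cc1OC | intermediate
3 | (E)-1-[4-(benzyloxy)-2-hydroxy-6-methoxyphenyl]-3-(dimethylamino)prop-2-en-1-one | CN(C)/C=C/C(=O)c1c(O)cc(OCc2ccccc2)cc1OC | intermediate
4 | 7-(benzyloxy)-3-iodo-5-methoxy-4H-chromen-4-one | COc1cc(OCc2ccccc2)cc2occ(I)c(=O)c12 | intermediate
5 | [2,4-bis(benzyloxy)phenyl]boronic acid | OB(O)c1ccc(OCc2ccccc2)cc1OCc1ccccc1 | starting material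
6 | 7-(benzyloxy)-3-[2,4-bis(benzyloxy)phenyl]-5-methoxy-4H-chromen-4-one | COc1cc(OCc2ccccc2)cc2occ(-c3ccc(OCc4ccccc4)cc3OCc3ccccc3)c(=O)c12 | intermediate
7 | racemic 7-(benzyloxy)-3-[2,4-bis(benzyloxy)phenyl]-5-methoxychroman-4-one | COc1cc(OCc2ccccc2)cc2OCC(c3ccc(OCc4ccccc4)cc3OCc3ccccc3)C(=O)c12 | intermediate
8 | (3R,4R)-7-(benzyloxy)-3-[2,4-bis(benzyloxy)phenyl]-5-methoxychroman-4-ol (cis) | COc1cc(OCc2ccccc2)cc2c1[C@H](O)[C@H](c1ccc(OCc3ccccc3)cc1OCc1ccccc1)CO2 | intermediate
9 | 4-[(3R)-7-hydroxy-5-methoxychroman-3-yl]benzene-1,3-diol | COc1cc(O)cc2c1C[C@H](c1ccc(O)cc1O)CO2 | intermediate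
10 | 5-[(tert-butyldimethylsilyl)oxy]-2-[(3R)-7-[(tert-butyldimethylsilyl)oxy]-5-methoxychroman-3-yl]phenol | COc1cc(O[Si](C)(C)C(C)(C)C)cc2c1C[C@H](c1ccc(O[Si](C)(C)C(C)(C)C)cc1O)CO2 | intermediate
11 | 3-methylbut-2-enal (prenal) | CC(C)=CC=O | starting material
12 | (3R)-7-[(tert-butyldimethylsilyl)oxy]-3-{5-[(tert-butyldimethylsilyl)oxy]-4-(2-methylprop-1-en-1-yl)-2-phenyl-4H-1,3,2-benzodioxaborinin-8-yl}-5-methoxychroman (both epimers at the dioxaborin C4) | COc1cc(O[Si](C)(C)C(C)(C)C)cc2c1C[C@H](c1ccc(O[Si](C)(C)C(C)(C)C)c3c1OB(c1ccccc1)OC3C=C(C)C)CO2 | intermediate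
13 | 3-[(tert-butyldimethylsilyl)oxy]-6-[(3R)-7-[(tert-butyldimethylsilyl)oxy]-5-methoxychroman-3-yl]-2-(3-methylbut-2-en-1-ylidene)cyclohexa-3,5-dien-1-one (exocyclic alkene geometry open) | COc1cc(O[Si](C)(C)C(C)(C)C)cc2c1C[C@H](C1=CC=C(O[Si](C)(C)C(C)(C)C)C(=CC=C(C)C)C1=O)CO2 | intermediate
14 | (3R)-7-[(tert-butyldimethylsilyl)oxy]-3-{5-[(tert-butyldimethylsilyl)oxy]-2,2-dimethyl-2H-chromen-8-yl}-5-methoxychroman | COc1cc(O[Si](C)(C)C(C)(C)C)cc2c1C[C@H](c1ccc(O[Si](C)(C)C(C)(C)C)c3c1OC(C)(C)C=C3)CO2 | intermediate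
15 | (3R)-3-(5-hydroxy-2,2-dimethyl-2H-chromen-8-yl)-5-methoxychroman-7-ol | COc1cc(O)cc2c1C[C@H](c1ccc(O)c3c1OC(C)(C)C=C3)CO2 | target

**Step count and risks**

Total step count: 8. Longest linear sequence: 8 (steps 1 to 8 from 1; 5 and 11 are bought).

Steps most likely to fail:

1. Step 7. The boron-tethered hydroxyalkylation at C3', which sits between O2' and the silyloxy group, may be too slow, so that prenal self-condenses or the silyl ethers are lost in hot acid before the annulation is complete. Fallback: from 10, O-alkylation with 3-chloro-3-methylbut-1-yne (CuCl2 cat., DBU, MeCN, 0 °C) should give (3R)-7-[(tert-butyldimethylsilyl)oxy]-3-{4-[(tert-butyldimethylsilyl)oxy]-2-[(2-methylbut-3-yn-2-yl)oxy]phenyl}-5-methoxychroman F1. Heating F1 in N,N-diethylaniline at about 180 °C should then bring about the aromatic propargyl Claisen rearrangement to C3', enolization, [1,5]-hydrogen shift and oxa-6π electrocyclization, which returns to the route at 14.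

2. Step 6. Discrimination between the hindered 2'-OH and the two unhindered phenols may be incomplete, giving mixtures of partly and fully silylated material. Fallback: from 8, hydrogenolysis without acid (H2 1 atm, Pd/C, EtOAc, rt) should remove only the benzyl ethers and give (3R,4R)-3-(2,4-dihydroxyphenyl)-5-methoxychroman-4,7-diol F2. A catalytic amount of PPTS in CH2Cl2 should close it to (6aR,11aR)-1-methoxy-6a,11a-dihydro-6H-benzofuro[3,2-c]chromene-3,9-diol F3, in which O2' is tied to C4 as a temporary ring. Exhaustive silylation (excess TBSCl, imidazole, DMF), which needs no selectivity, should give (6aR,11aR)-3,9-bis[(tert-butyldimethylsilyl)oxy]-1-methoxy-6a,11a-dihydro-6H-benzofuro[3,2-c]chromene F4. Hydrogenolysis of its benzylic C–O bond (H2, Pd/C, EtOAc/AcOH) should reopen the ring and release only the 2'-OH, returning to the route at 10.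

3. Step 4. Conjugate reduction of the electron-rich chromone by the ruthenium hydride may stall, or carbonyl reduction may outrun epimerization at C3, leading to low conversion or erosion of diastereo- and enantioselectivity. Fallback: from 6, NaBH4 (THF/EtOH) should give 7-(benzyloxy)-3-[2,4-bis(benzyloxy)phenyl]-5-methoxychroman-4-ol (stereoisomer mixture) F5, and TsOH (cat., toluene, 60 °C) should dehydrate it to 7-(benzyloxy)-3-[2,4-bis(benzyloxy)phenyl]-5-methoxy-2H-chromene F6. Iridium-catalysed asymmetric hydrogenation of the trisubstituted alkene ([Ir(cod)(tBu-PHOX)]BArF, ligand antipode chosen for the 3R product, H2 50 bar, CH2Cl2) should give (3R)-7-(benzyloxy)-3-[2,4-bis(benzyloxy)phenyl]-5-methoxychroman F7. Hydrogenolysis of the benzyl ethers (H2, Pd/C, EtOAc/EtOH) then returns to the route at 9.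

**Further compounds**

F1 | step 7 | (3R)-7-[(tert-butyldimethylsilyl)oxy]-3-{4-[(tert-butyldimethylsilyl)oxy]-2-[(2-methylbut-3-yn-2-yl)oxy]phenyl}-5-methoxychroman | COc1cc(O[Si](C)(C)C(C)(C)C)cc2c1C[C@H](c1ccc(O[Si](C)(C)C(C)(C)C)cc1OC(C)(C)C#C)CO2
F2 | step 6 | (3R,4R)-3-(2,4-dihydroxyphenyl)-5-methoxychroman-4,7-diol | COc1cc(O)cc2c1[C@H](O)[C@H](c1ccc(O)cc1O)CO2
F3 | step 6 | (6aR,11aR)-1-methoxy-6a,11a-dihydro-6H-benzofuro[3,2-c]chromene-3,9-diol | COc1cc(O)cc2c1[C@@H]1Oc3cc(O)ccc3[C@@H]1CO2
F4 | step 6 | (6aR,11aR)-3,9-bis[(tert-butyldimethylsilyl)oxy]-1-methoxy-6a,11a-dihydro-6H-benzofuro[3,2-c]chromene | COc1cc(O[Si](C)(C)C(C)(C)C)cc2c1[C@@H]1Oc3cc(O[Si](C)(C)C(C)(C)C)ccc3[C@@H]1CO2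
F5 | step 4 | 7-(benzyloxy)-3-[2,4-bis(benzyloxy)phenyl]-5-methoxychroman-4-ol (stereoisomer mixture) | COc1cc(OCc2ccccc2)cc2c1C(O)C(c1ccc(OCc3ccccc3)cc1OCc1ccccc1)CO2
F6 | step 4 | 7-(benzyloxy)-3-[2,4-bis(benzyloxy)phenyl]-5-methoxy-2H-chromene | COc1cc(OCc2ccccc2)cc2c1C=C(c1ccc(OCc3ccccc3)cc1OCc1ccccc1)CO2
F7 | step 4 | (3R)-7-(benzyloxy)-3-[2,4-bis(benzyloxy)phenyl]-5-methoxychroman | COc1cc(OCc2ccccc2)cc2c1C[C@H](c1ccc(OCc3ccccc3)cc1OCc1ccccc1)CO2
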